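**Retrosynthetic overview**
1. Target ⇐ lipase acetylation of the side-chain primary OH, methacryloylation of the ring CH2OH, and Eschenmoser methylenation of a trans-fused hydroxy γ-lactone.
2. γ-Lactone ⇐ oxidative lactonisation of a 5-hydroxy-6-(2-hydroxyethyl)cyclohex-2-enone, then hydride reduction of the enone C=O; enone ⇐ Stork–Danheiser addition of PMBOCH2Li to a furan-fused vinylogous ester that fixes which dione carbonyl receives the CH2O arm.
3. Vinylogous ester ⇐ 2-alkylcyclohexane-1,3-dione ⇐ amine-catalysed Michael addition of the dione to crotonaldehyde (side-chain stereocentre), then one-carbon extension.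
4. Cyclohexane-1,3-dione ⇐ Claisen-type cyclisation of a methyl ketone onto a butyrolactone ⇐ syn α-allyl β-hydroxy ester from a ketoreductase dynamic kinetic resolution (first two stereocentres).
5. Ring order: carbocycle (step 8) → temporary dihydrofuran (step 11, opened in step 15) → γ-lactone (step 16).

Assumption: the SMILES is read literally, giving a (3aR,4S,7aR) core with a (2S) side chain; fructone, tributyl(iodomethyl)stannane and screening kits of ketoreductases are taken as purchasable.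

Abbreviations: TBS = tert-butyldimethylsilyl, TBDPS = tert-butyldiphenylsilyl, PMB = 4-methoxybenzyl, Tf = trifluoromethanesulfonyl, PPTS = pyridinium 4-toluenesulfonate.

Step 1
Reactants: 1 ethyl 2-(2-methyl-1,3-dioxolan-2-yl)acetate (fructone)
Product: 2 2-(2-methyl-1,3-dioxolan-2-yl)acetic acid
Conditions: LiOH·H2O, THF/H2O 3:1, 0 °C → rt; then 1 M HCl to pH 3–4, 0 °C
Reagents that add atoms: lithium hydroxide, [Li+].[OH-]
Why: Ester saponification, in which the ketal is inert to base and survives the short cold acidification.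

Step 2
Reactants: 2 2-(2-methyl-1,3-dioxolan-2-yl)acetic acid; 3 potassium 3-ethoxy-3-oxopropanoate (KO2CCH2CO2Et)
Product: 5 ethyl 4-(2-methyl-1,3-dioxolan-2-yl)-3-oxobutanoate, via acyl imidazolide 4 (not isolated)
Conditions: 1,1'-carbonyldiimidazole, THF, rt; then 3, MgCl2, Et3N, MeCN, rt → 45 °C; cold 1 M HCl to pH 3
Reagents that add atoms: none
Why: Masamune–Brooks homologation, in which the magnesium chelate of the malonate half-ester is C-acylated by the imidazolide and loses CO2 on work-up to give the β-keto ester.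

Step 3
Reactants: 5 ethyl 4-(2-methyl-1,3-dioxolan-2-yl)-3-oxobutanoate; 6 3-bromoprop-1-ene (allyl bromide)
Product: 7 ethyl 2-allyl-4-(2-methyl-1,3-dioxolan-2-yl)-3-oxobutanoate (racemic)
Conditions: K2CO3, acetone, 50 °C
Reagents that add atoms: none
Why: Acetoacetic-ester-type C-alkylation at the doubly activated carbon, whose new stereocentre is deliberately left racemic because it epimerises freely between the two carbonyls.

Step 4
Reactants: 7 ethyl 2-allyl-4-(2-methyl-1,3-dioxolan-2-yl)-3-oxobutanoate (racemic)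
Product: 8 ethyl (2S,3R)-2-allyl-3-hydroxy-4-(2-methyl-1,3-dioxolan-2-yl)butanoate (syn)
Conditions: ketoreductase (NADPH-dependent, syn-selective enzyme chosen from a commercial panel), NADP+ (cat.), i-PrOH (10 % v/v), KH2PO4/K2HPO4 buffer pH 7.5, MgSO4 (2 mM), 30 °C
Reagents that add atoms: none
Why: Ketoreductase-catalysed asymmetric carbonyl reduction run as a dynamic kinetic resolution, in which the α-centre racemises in the buffer while the enzyme reduces only the (2S)-ketone from one face, so C-2 (S) and C-3 (R) are set together as the syn pair and alkene and ketal are untouched.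

Step 5
Reactants: 8 ethyl (2S,3R)-2-allyl-3-hydroxy-4-(2-methyl-1,3-dioxolan-2-yl)butanoate
Product: 9 ethyl (2S,3R)-2-allyl-3-(TBSO)-4-(2-methyl-1,3-dioxolan-2-yl)butanoate
Conditions: TBSOTf, 2,6-lutidine, CH2Cl2, −78 → 0 °C
Reagents that add atoms: tert-butyldimethylsilyl trifluoromethanesulfonate, CC(C)(C)[Si](C)(C)OS(=O)(=O)C(F)(F)F
Why: Silyl ether formation masks the secondary alcohol for the strongly basic ring closure of step 8.

Step 6
Reactants: 9 ethyl (2S,3R)-2-allyl-3-(TBSO)-4-(2-methyl-1,3-dioxolan-2-yl)butanoate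
Product: 10 ethyl (2S,3R)-3-(TBSO)-2-(2-hydroxyethyl)-4-(2-methyl-1,3-dioxolan-2-yl)butanoate
Conditions: O3, CH2Cl2/MeOH 4:1, NaHCO3, −78 °C; then NaBH4, −78 → 0 °C
Reagents that add atoms: ozone, [O-][O+]=O
Why: Ozonolysis of the only alkene with in-flask borohydride reduction turns the allyl group into a 2-hydroxyethyl arm without touching ester, ketal or stereocentres.

Step 7
Reactants: 10 ethyl (2S,3R)-3-(TBSO)-2-(2-hydroxyethyl)-4-(2-methyl-1,3-dioxolan-2-yl)butanoate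
Product: 11 (3S)-3-[(1R)-1-(TBSO)-3-oxobutyl]oxolan-2-one
Conditions: PPTS (0.2 equiv), acetone/H2O 9:1, 55 °C; then PhMe, 80 °C
Reagents that add atoms: water, O
Why: Mild acid hydrolyses the dioxolane to the methyl ketone and lactonises the γ-hydroxy ester, so the carboxyl carbon becomes an activated lactone acyl donor and the primary OH is internally protected.

Step 8
Reactants: 11 (3S)-3-[(1R)-1-(TBSO)-3-oxobutyl]oxolan-2-one
Product: 13 (4S,5R)-5-(TBSO)-4-[2-(TBSO)ethyl]cyclohexane-1,3-dione, via hydroxy-dione 12 (not isolated)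
Conditions: LiN(SiMe3)2 (2.2 equiv), THF, −78 → −30 °C; then TBSCl (1.2 equiv), −30 → 0 °C; AcOH, then pH 5 buffer
Reagents that add atoms: tert-butyl(chloro)dimethylsilane, CC(C)(C)[Si](C)(C)Cl
Why: Intramolecular Claisen (Dieckmann-type) acylation, in which the kinetic methyl-ketone enolate opens the lactone 6-exo-trig to the 1,3-dione enolate (an enolate on the methyl side cannot expel the β-silyloxy group), the released alkoxide is silylated in the same flask, and the trans arrangement of the two ring substituents follows from the syn pair of 8.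

Step 9
Reactants: 13 (4S,5R)-5-(TBSO)-4-[2-(TBSO)ethyl]cyclohexane-1,3-dione; 14 (E)-but-2-enal (crotonaldehyde)
Product: 15 (3S)-3-{(3S,4R)-4-(TBSO)-3-[2-(TBSO)ethyl]-2-hydroxy-6-oxocyclohex-1-en-1-yl}butanal (in equilibrium with its cyclic hemiacetals)
Conditions: (R)-α,α-diphenylprolinol trimethylsilyl ether (15 mol %), PhCO2H (15 mol %), CH2Cl2, 0 °C
Reagents that add atoms: none
Why: Iminium-catalysed asymmetric Michael addition, in which the dione enol attacks the E-iminium ion of crotonaldehyde on the face away from the CPh2OSiMe3 group, so the (R)-catalyst gives the (S)-methyl-bearing centre under catalyst control with the remote ring stereocentres not interfering.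

Step 10
Reactants: 15 (3S)-3-{(3S,4R)-4-(TBSO)-3-[2-(TBSO)ethyl]-2-hydroxy-6-oxocyclohex-1-en-1-yl}butanal
Product: 16 (4S,5R)-5-(TBSO)-4-[2-(TBSO)ethyl]-3-hydroxy-2-[(2S)-pent-4-en-2-yl]cyclohex-2-en-1-one (enol form of the 1,3-dione)
Conditions: Ph3PCH3Br (4 equiv), KN(SiMe3)2 (3.8 equiv), THF, 0 °C; add 15 at −78 °C → rt
Reagents that add atoms: methyltriphenylphosphonium bromide (used as its ylide), C[P+](c1ccccc1)(c1ccccc1)c1ccccc1.[Br-]
Why: Wittig methylenation, in which the basic ylide opens the hemiacetal to the enolate-aldehyde and methylenates the aldehyde faster than it enolises, adding the last side-chain carbon.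

Step 11
Reactants: 16 (4S,5R)-5-(TBSO)-4-[2-(TBSO)ethyl]-3-hydroxy-2-[(2S)-pent-4-en-2-yl]cyclohex-2-en-1-one
Product: 18 (3aS,4R)-4-(TBSO)-7-[(2S)-pent-4-en-2-yl]-3,3a,4,5-tetrahydro-1-benzofuran-6(2H)-one, via primary alcohol 17 (not isolated)
Conditions: HF·pyridine, pyridine/THF, 0 °C; then PPTS (cat.), PhH, 4 Å molecular sieves, 45 °C
Reagents that add atoms: none
Why: Selective cleavage of the primary silyl ether followed by acid-catalysed cyclodehydration onto the only carbonyl the alcohol can reach in a five-membered ring gives a cyclic vinylogous ester and so differentiates the two dione carbonyls unambiguously.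

Step 12
Reactants: 18 (3aS,4R)-4-(TBSO)-7-[(2S)-pent-4-en-2-yl]-3,3a,4,5-tetrahydro-1-benzofuran-6(2H)-one
Product: 19 (3aS,4R)-4-(TBSO)-7-[(2S)-5-hydroxypentan-2-yl]-3,3a,4,5-tetrahydro-1-benzofuran-6(2H)-one
Conditions: 9-BBN (1.5 equiv), THF, 0 °C → rt; then 30 % H2O2, 1 M NaOH, 0 °C
Reagents that add atoms: hydrogen peroxide, OO
Why: Anti-Markovnikov hydroboration–oxidation, in which 9-BBN reacts only with the terminal alkene because the tetrasubstituted push–pull alkene and the vinylogous ester carbonyl are inert.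

Step 13
Reactants: 19 (3aS,4R)-4-(TBSO)-7-[(2S)-5-hydroxypentan-2-yl]-3,3a,4,5-tetrahydro-1-benzofuran-6(2H)-one
Product: 20 (3aS,4R)-4-(TBSO)-7-[(2S)-5-(TBDPSO)pentan-2-yl]-3,3a,4,5-tetrahydro-1-benzofuran-6(2H)-one
Conditions: TBDPSCl, imidazole, CH2Cl2, 0 °C → rt
Reagents that add atoms: tert-butyl(chloro)diphenylsilane, CC(C)(C)[Si](Cl)(c1ccccc1)c1ccccc1
Why: Silylation of the primary alcohol with an acid-stable group that lasts through steps 15 to 22.

Step 14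
Reactants: 21 (4-methoxyphenyl)methanol; 22 tributyl(iodomethyl)stannane
Product: 23 tributyl{[(4-methoxybenzyl)oxy]methyl}stannane
Conditions: NaH, THF/DMF, 0 °C → rt
Reagents that add atoms: none
Why: Williamson ether synthesis (alkoxide SN2 on the iodomethylstannane) gives the tin precursor of the alkoxymethyl anion.

Step 15
Reactants: 20 (3aS,4R)-4-(TBSO)-7-[(2S)-5-(TBDPSO)pentan-2-yl]-3,3a,4,5-tetrahydro-1-benzofuran-6(2H)-one; 23 tributyl{[(4-methoxybenzyl)oxy]methyl}stannane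
Product: 25 (5R,6S)-5-hydroxy-6-(2-hydroxyethyl)-3-[(PMB-oxy)methyl]-2-[(2S)-5-(TBDPSO)pentan-2-yl]cyclohex-2-en-1-one, via tertiary carbinol 24 (not isolated)
Conditions: 23 (2 equiv), n-BuLi, THF, −78 °C; anhydrous CeCl3, −78 °C; 20, −78 → −40 °C; NH4Cl; then 3 M HCl/THF 1:4, rt
Reagents that add atoms: water, O
Why: Stork–Danheiser transposition, in which tin–lithium exchange gives PMBOCH2Li, its cerium reagent adds 1,2 to the vinylogous ester carbonyl without enolising it, and aqueous acid ionises the tertiary allylic carbinol, hydrolyses the oxocarbenium ion (opening the dihydrofuran) and removes the secondary silyl ether to leave the tetrasubstituted enone.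

Step 16
Reactants: 25 (5R,6S)-5-hydroxy-6-(2-hydroxyethyl)-3-[(PMB-oxy)methyl]-2-[(2S)-5-(TBDPSO)pentan-2-yl]cyclohex-2-en-1-one
Product: 27 (3aS,7aR)-6-[(PMB-oxy)methyl]-5-[(2S)-5-(TBDPSO)pentan-2-yl]-3,3a,7,7a-tetrahydro-1-benzofuran-2,4-dione, via lactol 26 (not isolated)
Conditions: TEMPO (0.2 equiv), PhI(OAc)2 (2.5 equiv), CH2Cl2, rt
Reagents that add atoms: none
Why: Oxidative lactonisation, in which only the primary alcohol is oxidised, the aldehyde is trapped by the neighbouring secondary hydroxyl as a lactol and oxidised on, and because the ketone oxygen is not yet an alcohol the lactone can only close onto O-7a, trans to the ring-fusion C–C bond.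

Step 17
Reactants: 27 (3aS,7aR)-6-[(PMB-oxy)methyl]-5-[(2S)-5-(TBDPSO)pentan-2-yl]-3,3a,7,7a-tetrahydro-1-benzofuran-2,4-dione
Product: 28 (3aR,4S,7aR)-4-hydroxy-6-[(PMB-oxy)methyl]-5-[(2S)-5-(TBDPSO)pentan-2-yl]-3a,4,7,7a-tetrahydro-1-benzofuran-2(3H)-one
Conditions: LiBH(s-Bu)3 (1.2 equiv), THF, −78 °C; AcOH quench
Reagents that add atoms: none
Why: 1,2-Reduction with a bulky borohydride, in which conjugate reduction is blocked by the fully substituted β-carbon and the hydride enters the ketone of the rigid trans-fused bicycle from the face opposite the adjacent C3a–C3 bond, giving the (4S) alcohol cis to that bond.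

Step 18
Reactants: 28 (3aR,4S,7aR)-4-hydroxy-6-[(PMB-oxy)methyl]-5-[(2S)-5-(TBDPSO)pentan-2-yl]-3a,4,7,7a-tetrahydro-1-benzofuran-2(3H)-one
Product: 29 (3aS,4S,7aR)-4-(TBSO)-6-[(PMB-oxy)methyl]-5-[(2S)-5-(TBDPSO)pentan-2-yl]-3a,4,7,7a-tetrahydro-1-benzofuran-2(3H)-one
Conditions: TBSOTf, 2,6-lutidine, CH2Cl2, −78 → 0 °C
Reagents that add atoms: tert-butyldimethylsilyl trifluoromethanesulfonate, CC(C)(C)[Si](C)(C)OS(=O)(=O)C(F)(F)F
Why: Silyl ether formation protects the hindered allylic alcohol for the enolate chemistry and the DDQ step (the 3a descriptor changes only through CIP priorities).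

Step 19
Reactants: 29 (3aS,4S,7aR)-4-(TBSO)-6-[(PMB-oxy)methyl]-5-[(2S)-5-(TBDPSO)pentan-2-yl]-3a,4,7,7a-tetrahydro-1-benzofuran-2(3H)-one
Product: 30 3-[(dimethylamino)methyl] derivative of 29 (C-3 epimer mixture, other centres unchanged)
Conditions: LiN(i-Pr)2 (1.2 equiv), THF, −78 °C; then H2C=NMe2+ I− (Eschenmoser's salt, 3 equiv), −78 °C → rt
Reagents that add atoms: N,N-dimethylmethyleneiminium iodide, C=[N+](C)C.[I-]
Why: Mannich reaction of the lactone lithium enolate with Eschenmoser's salt, where the configuration of the new α-centre is irrelevant because it is removed in step 20.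

Step 20
Reactants: 30 3-[(dimethylamino)methyl] lactone
Product: 32 (3aS,4S,7aR)-4-(TBSO)-6-[(PMB-oxy)methyl]-3-methylidene-5-[(2S)-5-(TBDPSO)pentan-2-yl]-3a,4,7,7a-tetrahydro-1-benzofuran-2(3H)-one, via ammonium iodide 31 (not isolated)
Conditions: MeI (10 equiv), MeOH, rt; then sat. aq. NaHCO3/CH2Cl2, rt
Reagents that add atoms: none
Why: N-Methylation followed by mild-base Hofmann-type β-elimination of trimethylamine gives the exocyclic α-methylene lactone.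

Step 21
Reactants: 32 α-methylene lactone PMB ether
Product: 33 (3aS,4S,7aR)-4-(TBSO)-6-(hydroxymethyl)-3-methylidene-5-[(2S)-5-(TBDPSO)pentan-2-yl]-3a,4,7,7a-tetrahydro-1-benzofuran-2(3H)-one
Conditions: DDQ (1.5 equiv), CH2Cl2/pH 7 buffer 10:1, 0 °C → rt
Reagents that add atoms: none
Why: Oxidative PMB ether cleavage (benzylic hydride abstraction by DDQ, then hydrolysis of the oxocarbenium ion) frees only the ring CH2OH.

Step 22
Reactants: 33 allylic primary alcohol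
Product: 34 [(3aS,4S,7aR)-4-(TBSO)-3-methylidene-2-oxo-5-[(2S)-5-(TBDPSO)pentan-2-yl]-2,3,3a,4,7,7a-hexahydro-1-benzofuran-6-yl]methyl 2-methylprop-2-enoate
Conditions: methacrylic anhydride (2 equiv), Et3N, DMAP (0.1 equiv), CH2Cl2, 0 °C
Reagents that add atoms: methacrylic anhydride, CC(=C)C(=O)OC(=O)C(C)=C
Why: DMAP-catalysed acylation of the single free (primary allylic) hydroxyl.

Step 23
Reactants: 34 bis-silyl methacrylate
Product: 35 [(3aR,4S,7aR)-4-hydroxy-5-[(2S)-5-hydroxypentan-2-yl]-3-methylidene-2-oxo-2,3,3a,4,7,7a-hexahydro-1-benzofuran-6-yl]methyl 2-methylprop-2-enoate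
Conditions: HF·pyridine, pyridine/THF, 0 °C → rt
Reagents that add atoms: none
Why: Fluoride desilylation under mildly acidic conditions removes both silyl ethers while the esters, the lactone and the two acrylate-type alkenes are left alone.

Step 24
Reactants: 35 diol
Product: 36 [(3aR,4S,7aR)-5-[(2S)-5-acetoxypentan-2-yl]-4-hydroxy-3-methylidene-2-oxo-2,3,3a,4,7,7a-hexahydro-1-benzofuran-6-yl]methyl 2-methylprop-2-enoate (CNP0122587.1)
Conditions: immobilised Candida antarctica lipase B, vinyl acetate (5 equiv), t-BuOMe, 30 °C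
Reagents that add atoms: vinyl acetate, CC(=O)OC=C
Why: Lipase-catalysed irreversible transesterification, in which the serine hydrolase acylates the unhindered primary alcohol and not the hindered secondary allylic one, under neutral conditions that spare both Michael acceptors.

**Compound list**
1 | ethyl 2-(2-methyl-1,3-dioxolan-2-yl)acetate | CCOC(=O)CC1(C)OCCO1 | starting material
2 | 2-(2-methyl-1,3-dioxolan-2-yl)acetic acid | OC(=O)CC1(C)OCCO1 | intermediate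
3 | potassium 3-ethoxy-3-oxopropanoate | CCOC(=O)CC(=O)[O-].[K+] | starting material
4 | 1-[2-(2-methyl-1,3-dioxolan-2-yl)acetyl]-1H-imidazole | O=C(CC1(C)OCCO1)n1ccnc1 | intermediate
5 | ethyl 4-(2-methyl-1,3-dioxolan-2-yl)-3-oxobutanoate | CCOC(=O)CC(=O)CC1(C)OCCO1 | intermediate
6 | 3-bromoprop-1-ene | C=CCBr | starting material
7 | ethyl 2-allyl-4-(2-methyl-1,3-dioxolan-2-yl)-3-oxobutanoate (racemic) | CCOC(=O)C(CC=C)C(=O)CC1(C)OCCO1 | intermediate
8 | ethyl (2S,3R)-2-allyl-3-hydroxy-4-(2-methyl-1,3-dioxolan-2-yl)butanoate | CCOC(=O)[C@@H](CC=C)[C@H](O)CC1(C)OCCO1 | intermediate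
9 | ethyl (2S,3R)-2-allyl-3-(TBSO)-4-(2-methyl-1,3-dioxolan-2-yl)butanoate | CCOC(=O)[C@@H](CC=C)[C@H](O[Si](C)(C)C(C)(C)C)CC1(C)OCCO1 | intermediate
10 | ethyl (2S,3R)-3-(TBSO)-2-(2-hydroxyethyl)-4-(2-methyl-1,3-dioxolan-2-yl)butanoate | CCOC(=O)[C@@H](CCO)[C@H](O[Si](C)(C)C(C)(C)C)CC1(C)OCCO1 | intermediate
11 | (3S)-3-[(1R)-1-(TBSO)-3-oxobutyl]oxolan-2-one | CC(=O)C[C@@H](O[Si](C)(C)C(C)(C)C)[C@@H]1CCOC1=O | intermediate
12 | (4S,5R)-5-(TBSO)-4-(2-hydroxyethyl)cyclohexane-1,3-dione (present as its dilithium salt) | O=C1CC(=O)C[C@@H](O[Si](C)(C)C(C)(C)C)[C@@H]1CCO | intermediate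
13 | (4S,5R)-5-(TBSO)-4-[2-(TBSO)ethyl]cyclohexane-1,3-dione | O=C1CC(=O)C[C@@H](O[Si](C)(C)C(C)(C)C)[C@@H]1CCO[Si](C)(C)C(C)(C)C | intermediate
14 | (E)-but-2-enal | C/C=C/C=O | starting material
15 | (3S)-3-{(3S,4R)-4-(TBSO)-3-[2-(TBSO)ethyl]-2-hydroxy-6-oxocyclohex-1-en-1-yl}butanal (open enol tautomer drawn) | O=C1C[C@@H](O[Si](C)(C)C(C)(C)C)[C@H](CCO[Si](C)(C)C(C)(C)C)C(O)=C1[C@@H](C)CC=O | intermediate
16 | (4S,5R)-5-(TBSO)-4-[2-(TBSO)ethyl]-3-hydroxy-2-[(2S)-pent-4-en-2-yl]cyclohex-2-en-1-one | O=C1C[C@@H](O[Si](C)(C)C(C)(C)C)[C@H](CCO[Si](C)(C)C(C)(C)C)C(O)=C1[C@@H](C)CC=C | intermediate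
17 | (4S,5R)-5-(TBSO)-3-hydroxy-4-(2-hydroxyethyl)-2-[(2S)-pent-4-en-2-yl]cyclohex-2-en-1-one | O=C1C[C@@H](O[Si](C)(C)C(C)(C)C)[C@H](CCO)C(O)=C1[C@@H](C)CC=C | intermediate
18 | (3aS,4R)-4-(TBSO)-7-[(2S)-pent-4-en-2-yl]-3,3a,4,5-tetrahydro-1-benzofuran-6(2H)-one | O=C1C[C@@H](O[Si](C)(C)C(C)(C)C)[C@@H]2CCOC2=C1[C@@H](C)CC=C | intermediate
19 | (3aS,4R)-4-(TBSO)-7-[(2S)-5-hydroxypentan-2-yl]-3,3a,4,5-tetrahydro-1-benzofuran-6(2H)-one | O=C1C[C@@H](O[Si](C)(C)C(C)(C)C)[C@@H]2CCOC2=C1[C@@H](C)CCCO | intermediate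
20 | (3aS,4R)-4-(TBSO)-7-[(2S)-5-(TBDPSO)pentan-2-yl]-3,3a,4,5-tetrahydro-1-benzofuran-6(2H)-one | O=C1C[C@@H](O[Si](C)(C)C(C)(C)C)[C@@H]2CCOC2=C1[C@@H](C)CCCO[Si](c1ccccc1)(c1ccccc1)C(C)(C)C | intermediate
21 | (4-methoxyphenyl)methanol | COc1ccc(CO)cc1 | starting material
22 | tributyl(iodomethyl)stannane | CCCC[Sn](CCCC)(CCCC)CI | starting material
23 | tributyl{[(4-methoxybenzyl)oxy]methyl}stannane | CCCC[Sn](CCCC)(CCCC)COCc1ccc(OC)cc1 | intermediate
24 | (3aS,4R)-4-(TBSO)-6-[(PMB-oxy)methyl]-7-[(2S)-5-(TBDPSO)pentan-2-yl]-2,3,3a,4,5,6-hexahydro-1-benzofuran-6-ol (both C-6 epimers) | OC1(COCc3ccc(OC)cc3)C[C@@H](O[Si](C)(C)C(C)(C)C)[C@@H]2CCOC2=C1[C@@H](C)CCCO[Si](c1ccccc1)(c1ccccc1)C(C)(C)C | intermediate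
25 | (5R,6S)-5-hydroxy-6-(2-hydroxyethyl)-3-[(PMB-oxy)methyl]-2-[(2S)-5-(TBDPSO)pentan-2-yl]cyclohex-2-en-1-one | O=C1C([C@@H](C)CCCO[Si](c2ccccc2)(c2ccccc2)C(C)(C)C)=C(COCc2ccc(OC)cc2)C[C@@H](O)[C@@H]1CCO | intermediate
26 | (3aS,7aR)-2-hydroxy-6-[(PMB-oxy)methyl]-5-[(2S)-5-(TBDPSO)pentan-2-yl]-3,3a,7,7a-tetrahydro-1-benzofuran-4(2H)-one (lactol, both C-2 epimers) | O=C1C([C@@H](C)CCCO[Si](c3ccccc3)(c3ccccc3)C(C)(C)C)=C(COCc3ccc(OC)cc3)C[C@H]2OC(O)C[C@H]12 | intermediate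
27 | (3aS,7aR)-6-[(PMB-oxy)methyl]-5-[(2S)-5-(TBDPSO)pentan-2-yl]-3,3a,7,7a-tetrahydro-1-benzofuran-2,4-dione | O=C1C([C@@H](C)CCCO[Si](c3ccccc3)(c3ccccc3)C(C)(C)C)=C(COCc3ccc(OC)cc3)C[C@H]2OC(=O)C[C@H]12 | intermediate
28 | (3aR,4S,7aR)-4-hydroxy-6-[(PMB-oxy)methyl]-5-[(2S)-5-(TBDPSO)pentan-2-yl]-3a,4,7,7a-tetrahydro-1-benzofuran-2(3H)-one | COc1ccc(COCC2=C([C@@H](C)CCCO[Si](c3ccccc3)(c3ccccc3)C(C)(C)C)[C@@H](O)[C@H]3CC(=O)O[C@@H]3C2)cc1 | intermediate
29 | (3aS,4S,7aR)-4-(TBSO)-6-[(PMB-oxy)methyl]-5-[(2S)-5-(TBDPSO)pentan-2-yl]-3a,4,7,7a-tetrahydro-1-benzofuran-2(3H)-one | COc1ccc(COCC2=C([C@@H](C)CCCO[Si](c3ccccc3)(c3ccccc3)C(C)(C)C)[C@@H](O[Si](C)(C)C(C)(C)C)[C@H]3CC(=O)O[C@@H]3C2)cc1 | intermediate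
30 | 3-[(dimethylamino)methyl] derivative of 29 (C-3 epimers) | COc1ccc(COCC2=C([C@@H](C)CCCO[Si](c3ccccc3)(c3ccccc3)C(C)(C)C)[C@@H](O[Si](C)(C)C(C)(C)C)[C@H]3C(CN(C)C)C(=O)O[C@@H]3C2)cc1 | intermediate
31 | trimethylammonium iodide of 30 | COc1ccc(COCC2=C([C@@H](C)CCCO[Si](c3ccccc3)(c3ccccc3)C(C)(C)C)[C@@H](O[Si](C)(C)C(C)(C)C)[C@H]3C(C[N+](C)(C)C)C(=O)O[C@@H]3C2)cc1.[I-] | intermediate
32 | (3aS,4S,7aR)-4-(TBSO)-6-[(PMB-oxy)methyl]-3-methylidene-5-[(2S)-5-(TBDPSO)pentan-2-yl]-3a,4,7,7a-tetrahydro-1-benzofuran-2(3H)-one | COc1ccc(COCC2=C([C@@H](C)CCCO[Si](c3ccccc3)(c3ccccc3)C(C)(C)C)[C@@H](O[Si](C)(C)C(C)(C)C)[C@H]3C(=C)C(=O)O[C@@H]3C2)cc1 | intermediate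
33 | (3aS,4S,7aR)-4-(TBSO)-6-(hydroxymethyl)-3-methylidene-5-[(2S)-5-(TBDPSO)pentan-2-yl]-3a,4,7,7a-tetrahydro-1-benzofuran-2(3H)-one | OCC1=C([C@@H](C)CCCO[Si](c2ccccc2)(c2ccccc2)C(C)(C)C)[C@@H](O[Si](C)(C)C(C)(C)C)[C@H]2C(=C)C(=O)O[C@@H]2C1 | intermediate
34 | [(3aS,4S,7aR)-4-(TBSO)-3-methylidene-2-oxo-5-[(2S)-5-(TBDPSO)pentan-2-yl]-2,3,3a,4,7,7a-hexahydro-1-benzofuran-6-yl]methyl 2-methylprop-2-enoate | C=C(C)C(=O)OCC1=C([C@@H](C)CCCO[Si](c2ccccc2)(c2ccccc2)C(C)(C)C)[C@@H](O[Si](C)(C)C(C)(C)C)[C@H]2C(=C)C(=O)O[C@@H]2C1 | intermediate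
35 | [(3aR,4S,7aR)-4-hydroxy-5-[(2S)-5-hydroxypentan-2-yl]-3-methylidene-2-oxo-2,3,3a,4,7,7a-hexahydro-1-benzofuran-6-yl]methyl 2-methylprop-2-enoate | C=C(C)C(=O)OCC1=C([C@@H](C)CCCO)[C@@H](O)[C@H]2C(=C)C(=O)O[C@@H]2C1 | intermediate
36 | [(3aR,4S,7aR)-5-[(2S)-5-acetoxypentan-2-yl]-4-hydroxy-3-methylidene-2-oxo-2,3,3a,4,7,7a-hexahydro-1-benzofuran-6-yl]methyl 2-methylprop-2-enoate | C=C(C)C(=O)OCC1=C([C@@H](C)CCCOC(C)=O)[C@@H](O)[C@H]2C(=C)C(=O)O[C@@H]2C1 | target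

**Count.** Total steps: 24. Longest linear sequence: 23 (steps 1–13 and 15–24; step 14 is a one-step side branch).

**Steps most likely to fail, each with one fallback**

Step 8. The enolate acylation runs next to a β-silyloxy group, so loss of TBSOH or deprotonation α to the lactone may compete. The fallback leaves from 11 and returns at 13. The lactone of 11 is opened with Me2AlN(OMe)Me (from AlMe3 and MeNH(OMe)·HCl, CH2Cl2, 0 °C) to (2S,3R)-3-(TBSO)-2-(2-hydroxyethyl)-N-methoxy-N-methyl-5-oxohexanamide F1. TBSCl/imidazole then gives the bis-silyl ether (2S,3R)-3-(TBSO)-2-[2-(TBSO)ethyl]-N-methoxy-N-methyl-5-oxohexanamide F2. LiN(SiMe3)2 (2.2 equiv, THF, −78 → 0 °C) closes the ring by attack of the methyl-ketone enolate on the amide, which has no competitively acidic α-proton and whose chelated tetrahedral intermediate holds until work-up, and this releases 13.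

Step 15. A thermally fragile α-alkoxy organolithium must add to a hindered vinylogous ester carbonyl. The fallback leaves from 16 and returns at 25, replacing carbonyl addition by cross-coupling. Tf2O/Et3N (CH2Cl2, −78 °C) sulfonylates the less hindered enol oxygen of 16, the one remote from the ring substituent, to give the vinylogous triflate (4S,5R)-5-(TBSO)-4-[2-(TBSO)ethyl]-3-oxo-2-[(2S)-pent-4-en-2-yl]cyclohex-1-en-1-yl trifluoromethanesulfonate F3; any regioisomer is separated here. Stille coupling with 23 (Pd(PPh3)4, a zerovalent palladium complex, LiCl, dioxane, 90 °C) transfers the CH2OPMB group and gives the enone (5R,6S)-5-(TBSO)-6-[2-(TBSO)ethyl]-3-[(PMB-oxy)methyl]-2-[(2S)-pent-4-en-2-yl]cyclohex-2-en-1-one F4. 9-BBN then H2O2/NaOH gives the primary alcohol (5R,6S)-5-(TBSO)-6-[2-(TBSO)ethyl]-2-[(2S)-5-hydroxypentan-2-yl]-3-[(PMB-oxy)methyl]cyclohex-2-en-1-one F5, and TBDPSCl/imidazole gives its TBDPS ether F6. 3 M HCl/THF removes both TBS groups to reach 25.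

Step 17. The facial selectivity of an external hydride on this hindered enone is the least certain stereochemical event. The fallback leaves from 25 and returns at 29; it reduces before lactonisation with internal hydride delivery. The primary OH of 25 is benzoylated (BzCl, 2,4,6-collidine, CH2Cl2, −78 °C) to give 2-[(1S,2R)-2-hydroxy-4-[(PMB-oxy)methyl]-6-oxo-5-[(2S)-5-(TBDPSO)pentan-2-yl]cyclohex-4-en-1-yl]ethyl benzoate F7. Evans–Tishchenko reduction (SmI2 15 mol %, PhCHO, THF, −10 °C) passes hydride from the hemiacetal on the secondary oxygen to the same face of the ketone, which by geometry gives the anti-1,3 relationship and leaves the new ring OH free in (1R,5S,6R)-6-[2-(benzoyloxy)ethyl]-5-hydroxy-3-[(PMB-oxy)methyl]-4-[(2S)-5-(TBDPSO)pentan-2-yl]cyclohex-3-en-1-yl benzoate F8. TBSOTf/2,6-lutidine gives its TBS ether F9, and K2CO3/MeOH removes both benzoates to give (1R,5S,6S)-5-(TBSO)-6-(2-hydroxyethyl)-3-[(PMB-oxy)methyl]-4-[(2S)-5-(TBDPSO)pentan-2-yl]cyclohex-3-en-1-ol F10. TEMPO/PhI(OAc)2 as in step 16 then closes the lactone to 29.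

Further compounds
F1 | step 8 | (2S,3R)-3-(TBSO)-2-(2-hydroxyethyl)-N-methoxy-N-methyl-5-oxohexanamide | CON(C)C(=O)[C@@H](CCO)[C@H](O[Si](C)(C)C(C)(C)C)CC(C)=O
F2 | step 8 | (2S,3R)-3-(TBSO)-2-[2-(TBSO)ethyl]-N-methoxy-N-methyl-5-oxohexanamide | CON(C)C(=O)[C@@H](CCO[Si](C)(C)C(C)(C)C)[C@H](O[Si](C)(C)C(C)(C)C)CC(C)=O
F3 | step 15 | (4S,5R)-5-(TBSO)-4-[2-(TBSO)ethyl]-3-oxo-2-[(2S)-pent-4-en-2-yl]cyclohex-1-en-1-yl trifluoromethanesulfonate | O=C1C([C@@H](C)CC=C)=C(OS(=O)(=O)C(F)(F)F)C[C@@H](O[Si](C)(C)C(C)(C)C)[C@@H]1CCO[Si](C)(C)C(C)(C)C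
F4 | step 15 | (5R,6S)-5-(TBSO)-6-[2-(TBSO)ethyl]-3-[(PMB-oxy)methyl]-2-[(2S)-pent-4-en-2-yl]cyclohex-2-en-1-one | O=C1C([C@@H](C)CC=C)=C(COCc2ccc(OC)cc2)C[C@@H](O[Si](C)(C)C(C)(C)C)[C@@H]1CCO[Si](C)(C)C(C)(C)C
F5 | step 15 | (5R,6S)-5-(TBSO)-6-[2-(TBSO)ethyl]-2-[(2S)-5-hydroxypentan-2-yl]-3-[(PMB-oxy)methyl]cyclohex-2-en-1-one | O=C1C([C@@H](C)CCCO)=C(COCc2ccc(OC)cc2)C[C@@H](O[Si](C)(C)C(C)(C)C)[C@@H]1CCO[Si](C)(C)C(C)(C)C
F6 | step 15 | (5R,6S)-5-(TBSO)-6-[2-(TBSO)ethyl]-3-[(PMB-oxy)methyl]-2-[(2S)-5-(TBDPSO)pentan-2-yl]cyclohex-2-en-1-one | O=C1C([C@@H](C)CCCO[Si](c2ccccc2)(c2ccccc2)C(C)(C)C)=C(COCc2ccc(OC)cc2)C[C@@H](O[Si](C)(C)C(C)(C)C)[C@@H]1CCO[Si](C)(C)C(C)(C)C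
F7 | step 17 | 2-[(1S,2R)-2-hydroxy-4-[(PMB-oxy)methyl]-6-oxo-5-[(2S)-5-(TBDPSO)pentan-2-yl]cyclohex-4-en-1-yl]ethyl benzoate | O=C1C([C@@H](C)CCCO[Si](c2ccccc2)(c2ccccc2)C(C)(C)C)=C(COCc2ccc(OC)cc2)C[C@@H](O)[C@@H]1CCOC(=O)c1ccccc1
F8 | step 17 | (1R,5S,6R)-6-[2-(benzoyloxy)ethyl]-5-hydroxy-3-[(PMB-oxy)methyl]-4-[(2S)-5-(TBDPSO)pentan-2-yl]cyclohex-3-en-1-yl benzoate | COc1ccc(COCC2=C([C@@H](C)CCCO[Si](c3ccccc3)(c3ccccc3)C(C)(C)C)[C@@H](O)[C@@H](CCOC(=O)c3ccccc3)[C@H](OC(=O)c3ccccc3)C2)cc1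
F9 | step 17 | (1R,5S,6S)-6-[2-(benzoyloxy)ethyl]-5-(TBSO)-3-[(PMB-oxy)methyl]-4-[(2S)-5-(TBDPSO)pentan-2-yl]cyclohex-3-en-1-yl benzoate | COc1ccc(COCC2=C([C@@H](C)CCCO[Si](c3ccccc3)(c3ccccc3)C(C)(C)C)[C@@H](O[Si](C)(C)C(C)(C)C)[C@@H](CCOC(=O)c3ccccc3)[C@H](OC(=O)c3ccccc3)C2)cc1
F10 | step 17 | (1R,5S,6S)-5-(TBSO)-6-(2-hydroxyethyl)-3-[(PMB-oxy)methyl]-4-[(2S)-5-(TBDPSO)pentan-2-yl]cyclohex-3-en-1-ol | COc1ccc(COCC2=C([C@@H](C)CCCO[Si](c3ccccc3)(c3ccccc3)C(C)(C)C)[C@@H](O[Si](C)(C)C(C)(C)C)[C@@H](CCO)[C@H](O)C2)cc1
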